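Everything rests on disconnecting ring B at C9–C10 and C7–C8 while C11 stays tied to the C2 oxygen. The feature exploited is the 1,3-relationship on ring A between the C2 oxygen (the later ketone) and quaternary C10, together with the oxidised C11 on C9. One intramolecular Diels–Alder reaction of a but-2-ynoate hung from C2–O onto the C10=C5–C6=C7 diene closes ring B and a six-membered lactone bridging ring A, and transfers the C2 configuration to C10. The precursor is the (S)-but-2-ynoate of 3,5,5-trimethyl-4-vinylcyclohex-3-en-1-ol, made from (4R,6R)-actinol; lactone opening, face-selective hydrogenation, deconjugation, etherification and C3 acyloxylation complete the target.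

Key step: step 6

Remark: drimane numbering is used (ring A = C1–C5 and C10, ring B = C5–C10, C11 on C9, C12 the methyl on C8); α and β mean anti and syn to the C10 methyl group; the target is (3S,5S,9R,10R).

Step 1
Reactants: 1 (4R,6R)-actinol, (4R,6R)-4-hydroxy-2,2,6-trimethylcyclohexan-1-one
Product: 2 (4R,6R)-4-[(tert-butyldimethylsilyl)oxy]-2,2,6-trimethylcyclohexan-1-one
Conditions: TBSCl, imidazole, DMF, rt
Reagents that add atoms: tert-butyldimethylsilyl chloride, CC(C)(C)[Si](C)(C)Cl
Why: Silyl ether protection of a secondary alcohol with a silyl chloride and imidazole, which masks the hydroxyl during the enolate chemistry and touches no stereocentre.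

Step 2
Reactants: 2 (4R,6R)-4-[(tert-butyldimethylsilyl)oxy]-2,2,6-trimethylcyclohexan-1-one
Product: 4 (4R)-4-[(tert-butyldimethylsilyl)oxy]-2,6,6-trimethylcyclohex-1-en-1-yl trifluoromethanesulfonate, via lithium enolate 3 (not isolated)
Conditions: LDA, THF, −78 to 0 °C; PhNTf2, −78 °C to rt; aq NH4Cl
Reagents that add atoms: N-phenylbis(trifluoromethanesulfonimide), O=S(=O)(N(c1ccccc1)S(=O)(=O)C(F)(F)F)C(F)(F)F; lithium diisopropylamide, [Li+].CC(C)[N-]C(C)C (lithium of 3 only)
Why: Enol triflate formation by O-sulfonylation of a ketone enolate: C2 is quaternary, so only the C6 hydrogen can be removed and a single tetrasubstituted enol triflate should form, erasing the C6 stereocentre and leaving C4 untouched.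

Step 3
Reactants: 4 (4R)-4-[(tert-butyldimethylsilyl)oxy]-2,6,6-trimethylcyclohex-1-en-1-yl trifluoromethanesulfonate; 5 tributyl(vinyl)stannane
Product: 6 tert-butyldimethyl{[(1R)-3,5,5-trimethyl-4-vinylcyclohex-3-en-1-yl]oxy}silane
Conditions: Pd(PPh3)4 (5 mol %), LiCl, THF, 65 °C
Reagents that add atoms: none
Why: Stille cross-coupling of an alkenyl triflate with a vinylstannane under zerovalent palladium and chloride assistance, a coupling for which hindered 2,6,6-trimethylcyclohexenyl triflates are established partners; it installs C6 and C7 of the diene.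

Step 4
Reactants: 6 tert-butyldimethyl{[(1R)-3,5,5-trimethyl-4-vinylcyclohex-3-en-1-yl]oxy}silane
Product: 7 (1R)-3,5,5-trimethyl-4-vinylcyclohex-3-en-1-ol
Conditions: TBAF, THF, 0 °C to rt
Reagents that add atoms: none
Why: Fluoride-mediated cleavage of the silyl ether under non-acidic conditions that the acid-sensitive diene should tolerate; the carbinol configuration is retained.

Step 5
Reactants: 7 (1R)-3,5,5-trimethyl-4-vinylcyclohex-3-en-1-ol; 8 but-2-ynoic acid
Product: 9 (1S)-3,5,5-trimethyl-4-vinylcyclohex-3-en-1-yl but-2-ynoate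
Conditions: PPh3, DIAD, THF, 0 °C (betaine formed first), then 8 and 7, 0 °C to rt
Reagents that add atoms: none
Why: Mitsunobu esterification, in which the acidic ynoic acid displaces the activated alcohol by SN2 with inversion to give the (S)-ester (the C2–O configuration needed for the tether); forming the betaine first limits phosphine addition to the ynoate.

Step 6
Reactants: 9 (1S)-3,5,5-trimethyl-4-vinylcyclohex-3-en-1-yl but-2-ynoate
Product: 10 (2R,10R)-drima-5,8-dien-11,2-olide, the tricyclic lactone in which O–C11(=O) links C2 to C9 on the α-face of ring A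
Conditions: 1,2-dichlorobenzene (0.01 M), BHT (10 mol %), argon, sealed tube, 180 °C
Reagents that add atoms: none
Why: Heating should bring about a concerted, thermally allowed [4+2] cycloaddition (closest known type: intramolecular Diels–Alder reaction of ester-tethered dienyl alkynoates) in which the alkyne C9≡C8 adds across the termini C10 and C7 of the s-cis diene, forming C9–C10 and C7–C8 and leaving the C5=C6 and C8=C9 double bonds. Ring B closes as the cyclohexa-1,4-diene made directly by the cycloaddition, the unsubstituted diene terminus C7 bonding to the β-carbon C8 of the ynoate. The six-membered lactone (C10–C1–C2–O–C11–C9) closes as the tether ring when C9 bonds to C10, which needs the s-cis ester rotamer and a pseudoaxial C2–O bond, so that the lactone spans C2 and C10 of ring A as a 2-oxabicyclo[3.3.1]nonane. The only new stereocentre, quaternary C10, is controlled by C2: the four-atom tether can deliver C9 only to the ring-A face that carries the C2 oxygen, so the (S)-ester should give 10R with the methyl anti to the oxygen bridge. Regiochemistry is fixed by the tether length, intermolecular cycloaddition and radical polymerisation are held back by high dilution and BHT, and the remaining risk is a [1,5]-hydrogen shift from the C10 methyl of the diene at this temperature.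

Step 7
Reactants: 10 (2R,10R)-drima-5,8-dien-11,2-olide
Product: 11 methyl (2R,10R)-2-hydroxydrima-5,8-dien-11-oate (2α-OH)
Conditions: K2CO3 (0.2 equiv), MeOH, 0 °C to rt; aq NH4Cl
Reagents that add atoms: methanol, CO
Why: Base-catalysed transesterification (methanolysis) of the bridged lactone, driven by release of the 1,3-diaxial bridge strain; the mild carbonate base should leave the skipped diene unisomerised.

Step 8
Reactants: 11 methyl (2R,10R)-2-hydroxydrima-5,8-dien-11-oate
Product: 12 methyl (2R,5R,10R)-2-hydroxydrim-8-en-11-oate (5α-H, trans-fused)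
Conditions: H2 (1 atm), 10% Pd/C, EtOAc, rt
Reagents that add atoms: none
Why: Heterogeneous catalytic hydrogenation: the trisubstituted C5=C6 bond should be reduced while the tetrasubstituted, ester-conjugated C8=C9 bond stays, and hydrogen is delivered to the α-face because the β-face is screened by the axial C10 and C4 methyls, setting C5 as 5α-H (trans-decalin), as is usual for Diels–Alder-derived drima-5,8-diene esters.

Step 9
Reactants: 12 methyl (2R,5R,10R)-2-hydroxydrim-8-en-11-oate
Product: 13 methyl (2R,5R,10R)-2-[(tert-butyldimethylsilyl)oxy]drim-8-en-11-oate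
Conditions: TBSCl, imidazole, DMF, rt
Reagents that add atoms: tert-butyldimethylsilyl chloride, CC(C)(C)[Si](C)(C)Cl
Why: Silyl ether protection of the equatorial C2 alcohol, so that it is distinguished from the C11 alcohol made later and survives base and hydride.

Step 10
Reactants: 13 methyl (2R,5R,10R)-2-[(tert-butyldimethylsilyl)oxy]drim-8-en-11-oate
Product: 15 methyl (2R,5R,9R,10R)-2-[(tert-butyldimethylsilyl)oxy]drim-7-en-11-oate (9α-H), via potassium dienolate 14 (not isolated)
Conditions: KOt-Bu (3 equiv), DMSO/THF, rt, 1 h; inverse quench into AcOH, THF/H2O, 0 °C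
Reagents that add atoms: potassium tert-butoxide, CC(C)(C)[O-].[K+] (potassium of 14 only)
Why: Base-mediated deconjugation of an α,β-unsaturated ester through its dienolate with kinetic α-protonation: under reversible alkoxide conditions the dienolate with the endocyclic C7=C8 bond should prevail over the exocyclic C8=C12 isomer (which a carbonyl-directed lithium amide would favour), and C9 is protonated axially on the α-face, anti to the C10 methyl, leaving the ester equatorial (9R).

Step 11
Reactants: 15 methyl (2R,5R,9R,10R)-2-[(tert-butyldimethylsilyl)oxy]drim-7-en-11-oate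
Product: 16 (2R,5R,9R,10R)-2-[(tert-butyldimethylsilyl)oxy]drim-7-en-11-ol
Conditions: LiAlH4, THF, 0 °C; aq NaOH work-up
Reagents that add atoms: none
Why: Hydride reduction of the ester to the primary alcohol, which is faster than enolisation at C9 and leaves the silyl ether and the trisubstituted alkene untouched.

Step 12
Reactants: 16 (2R,5R,9R,10R)-2-[(tert-butyldimethylsilyl)oxy]drim-7-en-11-ol; 17 umbelliferone (7-hydroxy-2H-chromen-2-one)
Product: 18 7-{[(2R,5R,9R,10R)-2-[(tert-butyldimethylsilyl)oxy]drim-7-en-11-yl]oxy}-2H-chromen-2-one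
Conditions: PPh3, DIAD, THF, 0 to 40 °C
Reagents that add atoms: none
Why: Mitsunobu etherification: the acidic 7-hydroxyl of the coumarin (pKa about 8) displaces the activated primary C11 alcohol by SN2 at a carbon that is not stereogenic, and the only other hydroxyl is silylated.

Step 13
Reactants: 18 7-{[(2R,5R,9R,10R)-2-[(tert-butyldimethylsilyl)oxy]drim-7-en-11-yl]oxy}-2H-chromen-2-one
Product: 19 7-{[(2R,5R,9R,10R)-2-hydroxydrim-7-en-11-yl]oxy}-2H-chromen-2-one
Conditions: HF·pyridine, THF/pyridine, 0 °C to rt
Reagents that add atoms: none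
Why: Fluoride cleavage of the silyl ether under buffered, non-basic conditions that should spare the coumarin lactone, the aryl ether and the alkene.

Step 14
Reactants: 19 7-{[(2R,5R,9R,10R)-2-hydroxydrim-7-en-11-yl]oxy}-2H-chromen-2-one
Product: 20 7-{[(5R,9R,10R)-2-oxodrim-7-en-11-yl]oxy}-2H-chromen-2-one
Conditions: Dess–Martin periodinane, CH2Cl2, rt
Reagents that add atoms: none
Why: Dess–Martin oxidation of the secondary alcohol to the C2 ketone under neutral conditions; this removes the relay stereocentre, and no α-stereocentre exists that could epimerise.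

Step 15
Reactants: 20 7-{[(5R,9R,10R)-2-oxodrim-7-en-11-yl]oxy}-2H-chromen-2-one
Product: 23 7-{[(5S,9R,10R)-3-diazo-2-oxodrim-7-en-11-yl]oxy}-2H-chromen-2-one, via lithium enolate 21 (not isolated), via trifluoroacetyl ketone 22 (not isolated)
Conditions: LiHMDS, THF, −78 °C; CF3CO2CH2CF3, −78 °C; aq HCl work-up; then 4-acetamidobenzenesulfonyl azide, Et3N, H2O (1 equiv), MeCN, rt
Reagents that add atoms: 4-acetamidobenzenesulfonyl azide, CC(=O)Nc1ccc(cc1)S(=O)(=O)N=[N+]=[N-] (diazo nitrogens of 23); 2,2,2-trifluoroethyl trifluoroacetate, O=C(OCC(F)(F)F)C(F)(F)F (trifluoroacetyl group of 22 only); lithium hexamethyldisilazide, [Li+].C[Si](C)(C)[N-][Si](C)(C)C (lithium of 21 only)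
Why: Detrifluoroacetylative diazo transfer (enolate C-acylation, then Regitz-type transfer with loss of the N-trifluoroacetyl sulfonamide): enolisation should go toward C3, because a C1 enolate would push C1–H into the peri space of C11 and its axial 1α-hydrogen is screened by H9α, and the coumarin should survive the non-nucleophilic base at −78 °C.

Step 16
Reactants: 23 7-{[(5S,9R,10R)-3-diazo-2-oxodrim-7-en-11-yl]oxy}-2H-chromen-2-one; 24 angelic acid, (Z)-2-methylbut-2-enoic acid
Product: 25 (3S,5S,9R,10R)-2-oxo-11-[(2-oxo-2H-chromen-7-yl)oxy]drim-7-en-3-yl (Z)-2-methylbut-2-enoate (target, 3β-angelate)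
Conditions: Rh2(OAc)4 (2 mol %), 24 (3 equiv), CH2Cl2, rt, slow addition of 23
Reagents that add atoms: none
Why: O–H insertion of a divalent rhodium carbenoid into a carboxylic acid, known for α-diazo ketones: the C3 carbenoid has no neighbouring C–H for a 1,2-shift (C4 is quaternary), excess acid outruns cyclopropanation, the enol intermediate should be protonated axially on the α-face so that the angelate ends equatorial (3β, S, also the more stable epimer), and the neutral conditions keep the Z-alkene of the angelate.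

Compound list
1 | (4R,6R)-actinol, (4R,6R)-4-hydroxy-2,2,6-trimethylcyclohexan-1-one | C[C@@H]1C[C@@H](O)CC(C)(C)C1=O | starting material
2 | (4R,6R)-4-[(tert-butyldimethylsilyl)oxy]-2,2,6-trimethylcyclohexan-1-one | C[C@@H]1C[C@@H](O[Si](C)(C)C(C)(C)C)CC(C)(C)C1=O | intermediate
3 | lithium (4R)-4-[(tert-butyldimethylsilyl)oxy]-2,6,6-trimethylcyclohex-1-en-1-olate | CC(C)(C)[Si](C)(C)O[C@@H]1CC(C)=C([O-])C(C)(C)C1.[Li+] | intermediate (not isolated)
4 | (4R)-4-[(tert-butyldimethylsilyl)oxy]-2,6,6-trimethylcyclohex-1-en-1-yl trifluoromethanesulfonate | CC(C)(C)[Si](C)(C)O[C@@H]1CC(C)=C(OS(=O)(=O)C(F)(F)F)C(C)(C)C1 | intermediate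
5 | tributyl(vinyl)stannane | C=C[Sn](CCCC)(CCCC)CCCC | starting material
6 | tert-butyldimethyl{[(1R)-3,5,5-trimethyl-4-vinylcyclohex-3-en-1-yl]oxy}silane | CC(C)(C)[Si](C)(C)O[C@@H]1CC(C)=C(C=C)C(C)(C)C1 | intermediate
7 | (1R)-3,5,5-trimethyl-4-vinylcyclohex-3-en-1-ol | O[C@@H]1CC(C)=C(C=C)C(C)(C)C1 | intermediate
8 | but-2-ynoic acid | CC#CC(=O)O | starting material
9 | (1S)-3,5,5-trimethyl-4-vinylcyclohex-3-en-1-yl but-2-ynoate (key-step precursor) | CC#CC(=O)O[C@H]1CC(C)=C(C=C)C(C)(C)C1 | intermediate
10 | (2R,10R)-drima-5,8-dien-11,2-olide (key-step product; lactone bridge α, C10 methyl β) | O=C1O[C@@H]2CC(C)(C)C3=CCC(C)=C1[C@]3(C)C2 | intermediate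
11 | methyl (2R,10R)-2-hydroxydrima-5,8-dien-11-oate (2α-OH) | O[C@@H]1CC(C)(C)C2=CCC(C)=C(C(=O)OC)[C@]2(C)C1 | intermediate
12 | methyl (2R,5R,10R)-2-hydroxydrim-8-en-11-oate (2α-OH, 5α-H) | O[C@@H]1CC(C)(C)[C@H]2CCC(C)=C(C(=O)OC)[C@]2(C)C1 | intermediate
13 | methyl (2R,5R,10R)-2-[(tert-butyldimethylsilyl)oxy]drim-8-en-11-oate | CC(C)(C)[Si](C)(C)O[C@@H]1CC(C)(C)[C@H]2CCC(C)=C(C(=O)OC)[C@]2(C)C1 | intermediate
14 | potassium dienolate of 13 (C9=C11 enolate, C7=C8 alkene) | CC(C)(C)[Si](C)(C)O[C@@H]1CC(C)(C)[C@H]2CC=C(C)C(=C([O-])OC)[C@]2(C)C1.[K+] | intermediate (not isolated)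
15 | methyl (2R,5R,9R,10R)-2-[(tert-butyldimethylsilyl)oxy]drim-7-en-11-oate (9α-H) | CC(C)(C)[Si](C)(C)O[C@@H]1CC(C)(C)[C@H]2CC=C(C)[C@@H](C(=O)OC)[C@]2(C)C1 | intermediate
16 | (2R,5R,9R,10R)-2-[(tert-butyldimethylsilyl)oxy]drim-7-en-11-ol | CC(C)(C)[Si](C)(C)O[C@@H]1CC(C)(C)[C@H]2CC=C(C)[C@@H](CO)[C@]2(C)C1 | intermediate
17 | umbelliferone, 7-hydroxy-2H-chromen-2-one | Oc1ccc2ccc(=O)oc2c1 | starting material
18 | 7-{[(2R,5R,9R,10R)-2-[(tert-butyldimethylsilyl)oxy]drim-7-en-11-yl]oxy}-2H-chromen-2-one | CC(C)(C)[Si](C)(C)O[C@@H]1CC(C)(C)[C@H]2CC=C(C)[C@@H](COc3ccc4ccc(=O)oc4c3)[C@]2(C)C1 | intermediate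
19 | 7-{[(2R,5R,9R,10R)-2-hydroxydrim-7-en-11-yl]oxy}-2H-chromen-2-one | O[C@@H]1CC(C)(C)[C@H]2CC=C(C)[C@@H](COc3ccc4ccc(=O)oc4c3)[C@]2(C)C1 | intermediate
20 | 7-{[(5R,9R,10R)-2-oxodrim-7-en-11-yl]oxy}-2H-chromen-2-one | O=C1CC(C)(C)[C@H]2CC=C(C)[C@@H](COc3ccc4ccc(=O)oc4c3)[C@]2(C)C1 | intermediate
21 | lithium C2–C3 enolate of 20 | [Li+].[O-]C1=CC(C)(C)[C@H]2CC=C(C)[C@@H](COc3ccc4ccc(=O)oc4c3)[C@]2(C)C1 | intermediate (not isolated)
22 | 3-(trifluoroacetyl) derivative of 20 (drawn as the diketo tautomer; C3 enolised, not stereodefined) | O=C1C(C(=O)C(F)(F)F)C(C)(C)[C@H]2CC=C(C)[C@@H](COc3ccc4ccc(=O)oc4c3)[C@]2(C)C1 | intermediate (not isolated)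
23 | 7-{[(5S,9R,10R)-3-diazo-2-oxodrim-7-en-11-yl]oxy}-2H-chromen-2-one | O=C1C(=[N+]=[N-])C(C)(C)[C@H]2CC=C(C)[C@@H](COc3ccc4ccc(=O)oc4c3)[C@]2(C)C1 | intermediate
24 | angelic acid, (Z)-2-methylbut-2-enoic acid | C/C=C(/C)C(=O)O | starting material
25 | (3S,5S,9R,10R)-2-oxo-11-[(2-oxo-2H-chromen-7-yl)oxy]drim-7-en-3-yl (Z)-2-methylbut-2-enoate | C/C=C(/C)C(=O)O[C@@H]1C(=O)C[C@@]2(C)[C@H](COc3ccc4ccc(=O)oc4c3)C(C)=CC[C@@H]2C1(C)C | target

Total step count: 16 steps. Longest linear sequence: 16 steps, from (4R,6R)-actinol 1 to target 25 (building blocks 5, 8, 17 and 24 are used as purchased).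

Steps most likely to fail

Step 6. The cycloaddition may be outrun by a [1,5]-hydrogen shift or by decomposition, because the reacting geometry needs both the disfavoured s-cis ester rotamer and a pseudoaxial C2–O bond that meets the 4α-methyl group. The fallback keeps the tether but uses a more reactive dienophile and sets out from dienol 7. Mitsunobu esterification with but-3-ynoic acid (PPh3, DIAD, THF) should give, with inversion, (1S)-3,5,5-trimethyl-4-vinylcyclohex-3-en-1-yl but-3-ynoate F1. Catalytic Et3N in CH2Cl2 should isomerise it to (1S)-3,5,5-trimethyl-4-vinylcyclohex-3-en-1-yl buta-2,3-dienoate F2. The allenoate α,β-double bond is a far better dienophile and should cyclise in toluene at 80–110 °C to the 9β-H drima-5,8(12)-dien-11,2-olide F3, whose C9 configuration is dictated by the bridge and is later lost. Catalytic DBU at 0 °C should then move the exocyclic double bond into conjugation and rejoin the route at lactone 10.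

Step 10. Deprotonation may occur at the C12 methyl and give the exocyclic 8(12)-ene, the dienolate may be reprotonated at C7 and return the conjugated ester, or the ester may be cleaved by adventitious hydroxide. The fallback moves the deconjugation to the aldehyde level with acid-free enol-ester trapping and sets out from ester 13. DIBAL-H (CH2Cl2, −78 °C) should give 2α-[(tert-butyldimethylsilyl)oxy]drim-8-en-11-ol F4, and MnO2 should oxidise it to 2α-[(tert-butyldimethylsilyl)oxy]drim-8-en-11-al F5. Ac2O, Et3N and catalytic DMAP at 80 °C should trap the more stable endocyclic dienol as 11-acetoxy-2α-[(tert-butyldimethylsilyl)oxy]drima-7,9(11)-diene F6. NaBH4 in aqueous ethanol then cleaves the enol acetate, the dienolate is protonated at C9 on the α-face, and the β,γ-unsaturated aldehyde is reduced at once (the classical deconjugative borohydride reduction of dienol acetates). This rejoins the route at alcohol 16 and also replaces step 11.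

Step 15. Kinetic enolisation may not distinguish C1 from C3, or trifluoroacetylation of the hindered enolate may stall, giving regioisomeric or no diazo ketone. The fallback replaces kinetic enolate trapping by a reversible condensation under thermodynamic control and sets out from ketone 20. Claisen formylation (NaH, HCO2Et, catalytic EtOH, THF) should give the chelated 3-(hydroxymethylene)-2-oxo compound F7; the C1 regioisomer, strained against C11, can revert. Regitz deformylative diazo transfer (4-acetamidobenzenesulfonyl azide, Et3N, MeCN) then rejoins the route at diazo ketone 23.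

Further compounds
F1 | step 6 | (1S)-3,5,5-trimethyl-4-vinylcyclohex-3-en-1-yl but-3-ynoate | C#CCC(=O)O[C@H]1CC(C)=C(C=C)C(C)(C)C1
F2 | step 6 | (1S)-3,5,5-trimethyl-4-vinylcyclohex-3-en-1-yl buta-2,3-dienoate | C=C=CC(=O)O[C@H]1CC(C)=C(C=C)C(C)(C)C1
F3 | step 6 | 9β-H drima-5,8(12)-dien-11,2-olide (lactone bridge α, C10 methyl β) | O=C1O[C@@H]2CC(C)(C)C3=CCC(=C)[C@H]1[C@]3(C)C2
F4 | step 10 | 2α-[(tert-butyldimethylsilyl)oxy]drim-8-en-11-ol (5α-H) | CC(C)(C)[Si](C)(C)O[C@@H]1CC(C)(C)[C@H]2CCC(C)=C(CO)[C@]2(C)C1
F5 | step 10 | 2α-[(tert-butyldimethylsilyl)oxy]drim-8-en-11-al (5α-H) | CC(C)(C)[Si](C)(C)O[C@@H]1CC(C)(C)[C@H]2CCC(C)=C(C=O)[C@]2(C)C1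
F6 | step 10 | 11-acetoxy-2α-[(tert-butyldimethylsilyl)oxy]drima-7,9(11)-diene (enol acetate geometry not defined) | CC(C)(C)[Si](C)(C)O[C@@H]1CC(C)(C)[C@H]2CC=C(C)C(=COC(C)=O)[C@]2(C)C1
F7 | step 15 | 7-{[3-(hydroxymethylene)-2-oxodrim-7-en-11-yl]oxy}-2H-chromen-2-one (chelated Z-enol; 5α-H, 9α-H) | O/C=C1\C(=O)C[C@@]2(C)[C@H](COc3ccc4ccc(=O)oc4c3)C(C)=CC[C@@H]2C1(C)C
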